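## The problem

Target 11 is (4S)-5,7-dihydroxy-4-phenyl-8-(3-phenylpropanoyl)-3,4-dihydro-2H-chromen-2-one. Chromanone numbering is used throughout: O1, lactone carbonyl C2, methylene C3, phenyl-bearing methine C4, then C4a, C5 to C8 and C8a of the benzene ring.

- The only stereocentre, C4, is a doubly benzylic methine with no neighbouring stereocentre to relay from. It has to be set by a catalyst, next to a hexasubstituted benzene ring.
- C4a is flanked by two oxygens, O5 and the lactone oxygen on C8a. Any hydroxy acid or hydroxy ester on the way can therefore lactonise to either side, giving the wanted 8-acyl lactone or its 6-acyl isomer.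
- The two lactones interconvert only by ring opening, so every acidic, basic or nucleophilic step with O5 free risks scrambling.
- The C8 ketone makes the phloroglucinol a vinylogous acid. It is then a poor carbon nucleophile for an enantioselective conjugate addition at C4a, and acylation of a preformed dihydrocoumarin chooses badly between C6 and C8.
- The aryl ester lactone is cleaved by alkoxide, hydroxide and amines, the free phenols oxidise in base, and the end game must not reduce the aryl ketone.
- The feature that makes the key step possible: the ring C4a–C5–C6–C7–C8–C8a, with oxygen on alternate carbons and the acyl group on C8, is a Claisen-folded polyketide and an isomer of a 2-pyrone. C8a is the pyrone carbonyl C2, C4a is C3, C5 is C4, C6 is C5, C7 is C6, and C8 is the methylene of a 6-(2-oxoalkyl) arm.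
- In that pyrone the three oxygens of the target ring are three different kinds of oxygen: carbonyl oxygen (becomes O1), enol oxygen (becomes O5) and ring oxygen (becomes O7). Its C3 is the carbon of a pKa 5 enol, an excellent partner for catalytic enantioselective conjugate addition.

## Retrosynthesis

The difficulty is a stereocentre and a regiochemical choice that both sit at C4a. Both disappear if the benzene ring does not yet exist when the stereocentre is made, and is then generated from a ring whose oxygens are already different.

**11 from 10.** The O5–CH2Ph bond is cut. Benzyl ether 10 differs from 11 only in this mask. Hydrogenolysis is neutral, so the lactone cannot move to O5 in the last step. The benzyl group is also the marker that keeps O5 from lactonising earlier.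

**10 from 7 (key).** Two bonds are cut: the arene bond C8–C8a and the lactone bond O1–C2. Undoing the Claisen condensation and re-closing the ester on the C7 oxygen gives pyrone 7, via open-chain enoate 8 and phenol ester 9.
- Against the neighbouring cuts: cutting C4–C4a (Friedel–Crafts type) leaves an enantioselective addition of a deactivated arene and the O5/O8a choice. Cutting C8–C(=O) leaves the C6/C8 choice. Cutting the ring itself removes both, because every substituent position is written into 7.
- Simplification: 7 is a monocyclic pyrone, against a hexasubstituted benzolactone.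
- Asked of the forward reaction: alkoxide must open the pyrone at C2, the diketone carbon must C-acylate the new ester, and the lactone must close on the C8a oxygen only.

**7 from 5 and 6.** The bond between the pyrone 6-methylene and the ketone carbonyl is cut. Forward, the vinylogous anion of the 6-methyl group of 5 is acylated by N-methoxy-N-methylamide 6. This is preferred to carrying the keto arm through the stereocentre-forming step, where its active methylene would compete as a nucleophile.

**5 from 3.** The benzyl ester C–O bond and the O4–benzyl bond are cut. Enol lactone 3 already contains both as an activated ester of the pyrone enol. Forward, benzyl alcohol opens it to 4 and the freed enol is benzylated. Every alkoxy group is chosen as benzyl so that alkoxide exchange in the key step is degenerate.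

**3 from 1 and 2.** The C4–C4a bond and the lactone O–C2 bond are cut. Forward, this is a carbene-catalysed oxidative [3+3] annulation of triacetic acid lactone 1 with cinnamaldehyde 2. It sets C4 on the acidic enol, where this reaction type is established, rather than on an arene. Both partners are bulk chemicals.

## Roads not taken

**Alternative 1 (the obvious one):** cut C4–C4a and O1–C2 on the intact arene.
- Forward key step: acid-mediated hydroarylation and lactonisation of 2',4',6'-trihydroxydihydrochalcone A1 with cinnamic acid.
- It gives a racemate. Each free ring carbon of A1 has two flanking hydroxyls, so the 6-acyl lactone A2 forms alongside the target. Resolution would discard half of the material.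
- A catalytic enantioselective version would need the acyl-deactivated arene carbon to add to a cinnamoyl electrophile. Close precedent covers naphthols and very electron-rich phenols only.
- The chosen plan sets C4 on a pKa 5 enol and fixes the lactone oxygen by construction.

**Alternative 2:** cut the two C–H bonds at C3 and C4, that is, start from a flat coumarin.
- Forward: Pechmann product 5,7-dihydroxy-4-phenylcoumarin A3 is acylated to the 8-acyl coumarin A4. A4 is then reduced enantioselectively at C3=C4 with copper hydride from Cu(OAc)2, a chiral bisphosphine and a silane.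
- The acylation of A3 has the C6/C8 problem.
- The β,β-disubstituted double bond is shielded by the peri oxygen on C5 and by the twisted 4-phenyl group.
- The aryl ketone competes for hydride.
- Copper hydride reduction of coumarins tends to open the lactone, which brings the O5/O8a choice back.

**Alternative 3:** cut C3–C4 and O1–C2 through an ortho-quinone methide.
- Forward: sulfone A5 is eliminated to the quinone methide. A malonate adds under a chiral bifunctional base catalyst to give lactone ester A6, which is then dealkoxycarbonylated and deprotected.
- A5 needs a fully differentiated acylphloroglucinol and a three-component sulfone synthesis.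
- The extra carboxyl must be removed under conditions (heat, halide, water) that open the aryl lactone.
- The route would take about eight steps, against five.

Key step: step 4

Assumption: the facial sense of the chiral triazolium in step 1 is taken from the usual model; whichever antipode of the precatalyst gives (4S)-3 is used (both are catalogue compounds), and 6 is taken as a catalogue compound.

## Route

Step 1
Reactants: 1 4-hydroxy-6-methyl-2H-pyran-2-one (triacetic acid lactone); 2 (E)-cinnamaldehyde
Product: 3 (4S)-7-methyl-4-phenyl-3,4-dihydro-2H,5H-pyrano[4,3-b]pyran-2,5-dione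
Conditions: chiral aminoindanol-derived N-mesityl triazolium chloride (10 mol %), 3,3',5,5'-tetra-tert-butyl-4,4'-diphenoquinone (1.2 equiv), NaOAc (20 mol %), toluene, 25 °C
Reagents that add atoms: none
Why: Oxidative N-heterocyclic carbene catalysis: the carbene–aldehyde adduct is oxidised by the quinone to a catalyst-bound α,β-unsaturated acyl azolium, the enol carbon C3 of 1 adds to its β-carbon, and enol lactonisation releases the carbene. This [3+3] annulation is well precedented for cyclic 1,3-dicarbonyl enols. The C4 stereocentre is set by the catalyst, whose indane wall shields one face of the acyl azolium.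

Step 2
Reactants: 3 (4S)-7-methyl-4-phenyl-3,4-dihydro-2H,5H-pyrano[4,3-b]pyran-2,5-dione
Product: 5 benzyl (3S)-3-[4-(benzyloxy)-6-methyl-2-oxo-2H-pyran-3-yl]-3-phenylpropanoate, via hydroxypyrone benzyl ester 4 (not isolated)
Conditions: BnOH (1.5 equiv), K2CO3 (2 equiv), DMF, 25 °C; then BnBr (1.2 equiv), 40 °C
Reagents that add atoms: benzyl alcohol OCc1ccccc1; benzyl bromide BrCc1ccccc1
Why: The enol lactone of 3 is an activated ester (its leaving group is the pKa 5 pyrone enolate) and should undergo alcoholysis at room temperature. The pyrone enolate of 4 is then O-benzylated in the same flask (ambident-anion alkylation; O4 is favoured in a dipolar aprotic solvent with C3 blocked). The stereocentre is not touched.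

Step 3
Reactants: 5 benzyl (3S)-3-[4-(benzyloxy)-6-methyl-2-oxo-2H-pyran-3-yl]-3-phenylpropanoate; 6 N-methoxy-N-methyl-3-phenylpropanamide
Product: 7 benzyl (3S)-3-[4-(benzyloxy)-2-oxo-6-(2-oxo-4-phenylbutyl)-2H-pyran-3-yl]-3-phenylpropanoate
Conditions: LiN(SiMe3)2 (1.1 equiv), THF, −78 °C; then 6 (1.2 equiv), −78 to −20 °C; aq. NH4Cl
Reagents that add atoms: none
Why: Vinylogous (lateral) deprotonation of a 4-alkoxy-6-methyl-2-pyrone gives the extended dienolate, which is C-acylated at the exocyclic carbon. The N-methoxy-N-methylamide holds the tetrahedral chelate until work-up, so there is no over-addition and no foreign alkoxide is released. The stereocentre is remote from every acidic site.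

Step 4
Reactants: 7 benzyl (3S)-3-[4-(benzyloxy)-2-oxo-6-(2-oxo-4-phenylbutyl)-2H-pyran-3-yl]-3-phenylpropanoate
Product: 10 (4S)-5-(benzyloxy)-7-hydroxy-4-phenyl-8-(3-phenylpropanoyl)-3,4-dihydro-2H-chromen-2-one, via ring-opened triketo diester 8 (not isolated), via acylphloroglucinol benzyl ester 9 (not isolated)
Conditions: Mg(OCH2Ph)2 (3 equiv, from Bu2Mg and BnOH), BnOH/THF, 65 °C; 1 M HCl; then TsOH·H2O (10 mol %), toluene, 60 °C
Reagents that add atoms: none
Why: This is the alkoxide-induced pyrone-to-phloroglucinol ring transformation (ring opening, then Claisen condensation), the benzyl-alkoxide version of the classical Mg(OMe)2 conversion of 6-(2-oxoalkyl)-2-pyrones into acylphloroglucinols. Benzyloxide adds to the lactone carbonyl C2 of 7 and the ring oxygen leaves as the C6 enolate, giving the magnesium chelate of 8 with the new ester and the C5 methylene held cis on the C3=C4 bond by the geometry of the former ring. The benzene ring closes by 6-exo-trig C-acylation of the 1,3-diketone carbon on that ester (bond C8–C8a of the target), and loss of benzyloxide and enolisation give phenol 9 irreversibly; the other carbon nucleophiles of 8 could reach the ester only through four- or eight-membered rings, and re-closure through oxygen merely returns 7. On acidification the lactone closes by 6-exo-trig attack of the C8a hydroxyl on the side-chain benzyl ester, the only ortho hydroxyl available because the oxygen on C5 arrives benzylated from the pyrone enol. The pyrone thus secures the regiochemistry that a preformed phloroglucinol cannot: its carbonyl oxygen becomes O1, its enol oxygen O5 and its ring oxygen O7. Every alkoxy group and the base are benzyl, so alkoxide exchange at C4 or at either ester is degenerate. No stereocentre is formed; C4 is carried through unchanged because its hydrogen is not acidified in 7, 8 or 9.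

Step 5
Reactants: 10 (4S)-5-(benzyloxy)-7-hydroxy-4-phenyl-8-(3-phenylpropanoyl)-3,4-dihydro-2H-chromen-2-one
Product: 11 (4S)-5,7-dihydroxy-4-phenyl-8-(3-phenylpropanoyl)-3,4-dihydro-2H-chromen-2-one
Conditions: H2 (1 atm), Pd/C (10 % Pd on carbon), EtOAc, 25 °C
Reagents that add atoms: none
Why: Hydrogenolysis of the aryl benzyl ether under neutral conditions. The lactone cannot migrate to O5 without ring opening, and the hydrogen-bonded ortho-hydroxyaryl ketone should be reduced far more slowly than the ether is cleaved. No stereocentre is affected.

## Compound list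

1 | 4-hydroxy-6-methyl-2H-pyran-2-one | CC1=CC(O)=CC(=O)O1 | starting material
2 | (E)-cinnamaldehyde | O=C/C=C/c1ccccc1 | starting material
3 | (4S)-7-methyl-4-phenyl-3,4-dihydro-2H,5H-pyrano[4,3-b]pyran-2,5-dione | O=C1C[C@@H](c2ccccc2)C2=C(O1)C=C(C)OC2=O | intermediate
4 | benzyl (3S)-3-(4-hydroxy-6-methyl-2-oxo-2H-pyran-3-yl)-3-phenylpropanoate | O=C(OCc1ccccc1)C[C@@H](c1ccccc1)C1=C(O)C=C(C)OC1=O | intermediate
5 | benzyl (3S)-3-[4-(benzyloxy)-6-methyl-2-oxo-2H-pyran-3-yl]-3-phenylpropanoate | O=C(OCc1ccccc1)C[C@@H](c1ccccc1)C1=C(OCc2ccccc2)C=C(C)OC1=O | intermediate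
6 | N-methoxy-N-methyl-3-phenylpropanamide | CON(C)C(=O)CCc1ccccc1 | starting material
7 | benzyl (3S)-3-[4-(benzyloxy)-2-oxo-6-(2-oxo-4-phenylbutyl)-2H-pyran-3-yl]-3-phenylpropanoate | O=C(OCc1ccccc1)C[C@@H](c1ccccc1)C1=C(OCc2ccccc2)C=C(CC(=O)CCc2ccccc2)OC1=O | intermediate
8 | dibenzyl (2E,3S)-2-[1-(benzyloxy)-3,5-dioxo-7-phenylheptylidene]-3-phenylpentanedioate | O=C(OCc1ccccc1)C[C@@H](c1ccccc1)/C(C(=O)OCc1ccccc1)=C(\OCc1ccccc1)CC(=O)CC(=O)CCc1ccccc1 | intermediate
9 | benzyl (3S)-3-[6-(benzyloxy)-2,4-dihydroxy-3-(3-phenylpropanoyl)phenyl]-3-phenylpropanoate | O=C(OCc1ccccc1)C[C@@H](c1ccccc1)c1c(OCc2ccccc2)cc(O)c(C(=O)CCc2ccccc2)c1O | intermediate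
10 | (4S)-5-(benzyloxy)-7-hydroxy-4-phenyl-8-(3-phenylpropanoyl)-3,4-dihydro-2H-chromen-2-one | O=C1C[C@@H](c2ccccc2)c2c(OCc3ccccc3)cc(O)c(C(=O)CCc3ccccc3)c2O1 | intermediate
11 | (4S)-5,7-dihydroxy-4-phenyl-8-(3-phenylpropanoyl)-3,4-dihydro-2H-chromen-2-one | O=C1C[C@@H](c2ccccc2)c2c(O)cc(O)c(C(=O)CCc3ccccc3)c2O1 | target

## Step count and risk

Total steps: 5. Longest linear sequence: 5 (1, 3, 5, 7, 10, 11).

**Step 4 (key step).**
- What may go wrong: the side-chain enolate may deactivate the pyrone carbonyl so that ring opening stalls. Alkoxide may attack C6 instead of C2. The diketone enol oxygen may cyclise onto C4 with loss of benzyloxide (4-pyranone formation) faster than the carbon closes on the ester.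
- Fallback (sets out from 2, returns at 10): the arene is taken ready-made.
  - Phloroglucinol is acylated with 3-phenylpropanoyl chloride and AlCl3 to 1-(2,4,6-trihydroxyphenyl)-3-phenylpropan-1-one F1 (the same compound as A1).
  - The non-chelated para hydroxyl of F1 is benzylated (BnBr 1 equiv, K2CO3) to 1-[4-(benzyloxy)-2,6-dihydroxyphenyl]-3-phenylpropan-1-one F2.
  - F2 is symmetric, so the carbene-catalysed oxidative annulation of step 1, applied to F2 and 2, can only give 10: the C–C bond forms at either equivalent ring carbon and the lactone closes on the one free ortho oxygen.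
  - This moves the enantioselective step from a proven enol to a deactivated phenol, which is why it is the fallback and not the route.

**Step 3.**
- What may go wrong: competing enolisation of the benzyl ester (acylation or self-condensation at the wrong carbon), or proton transfer between the product and the dienolate that stops conversion.
- Fallback (sets out from 1, returns at 7): the order is reversed.
  - The dianion of 1 (LiN(iPr)2, 2.2 equiv) is acylated with 6 to 4-hydroxy-6-(2-oxo-4-phenylbutyl)-2H-pyran-2-one F3.
  - F3 is annulated with 2 as in step 1 to (4S)-7-(2-oxo-4-phenylbutyl)-4-phenyl-3,4-dihydro-2H,5H-pyrano[4,3-b]pyran-2,5-dione F4. The pKa gap between the pyrone enol and the side-chain methylene should direct the reaction to C3.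
  - F4 is opened with benzyl alcohol to benzyl (3S)-3-[4-hydroxy-2-oxo-6-(2-oxo-4-phenylbutyl)-2H-pyran-3-yl]-3-phenylpropanoate F5.
  - F5 is O-benzylated under Mitsunobu conditions (BnOH, PPh3, diisopropyl azodicarboxylate), which address only the acidic pyrone hydroxyl, to give 7.

**Step 1.**
- What may go wrong: insufficient facial selectivity with this enol, or O-acylation of 1 without ring closure.
- Fallback (sets out from 1 and 2, returns at 3): iminium catalysis replaces carbene catalysis.
  - α,α-Diphenylprolinol trimethylsilyl ether (antipode chosen for 4S) catalyses the Michael addition of 1 to 2, giving lactol (4S)-2-hydroxy-7-methyl-4-phenyl-3,4-dihydro-2H,5H-pyrano[4,3-b]pyran-5-one F6 as an anomeric mixture.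
  - F6 is oxidised to 3 with TEMPO and PhI(OAc)2.

**Step 2.**
- What may go wrong: benzylation of the ambident pyrone anion at the carbonyl oxygen (giving the 4-pyranone ether) or at C3 instead of O4.
- Fallback (sets out from 4, isolated after the alcoholysis, returns at 5): the C4–O bond is made by substitution at carbon instead of alkylation at oxygen.
  - 4 is sulfonylated (TsCl, Et3N) to benzyl (3S)-3-[6-methyl-4-(4-methylbenzenesulfonyloxy)-2-oxo-2H-pyran-3-yl]-3-phenylpropanoate F7.
  - Addition–elimination at C4 with benzyl alcohol and K2CO3 gives 5 with no ambiguity about the oxygen.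

## Further compounds

F1 | step 4 | 1-(2,4,6-trihydroxyphenyl)-3-phenylpropan-1-one | O=C(CCc1ccccc1)c1c(O)cc(O)cc1O
F2 | step 4 | 1-[4-(benzyloxy)-2,6-dihydroxyphenyl]-3-phenylpropan-1-one | O=C(CCc1ccccc1)c1c(O)cc(OCc2ccccc2)cc1O
F3 | step 3 | 4-hydroxy-6-(2-oxo-4-phenylbutyl)-2H-pyran-2-one | O=C(CCc1ccccc1)CC1=CC(O)=CC(=O)O1
F4 | step 3 | (4S)-7-(2-oxo-4-phenylbutyl)-4-phenyl-3,4-dihydro-2H,5H-pyrano[4,3-b]pyran-2,5-dione | O=C1C[C@@H](c2ccccc2)C2=C(O1)C=C(CC(=O)CCc3ccccc3)OC2=O
F5 | step 3 | benzyl (3S)-3-[4-hydroxy-2-oxo-6-(2-oxo-4-phenylbutyl)-2H-pyran-3-yl]-3-phenylpropanoate | O=C(OCc1ccccc1)C[C@@H](c1ccccc1)C1=C(O)C=C(CC(=O)CCc2ccccc2)OC1=O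
F6 | step 1 | (4S)-2-hydroxy-7-methyl-4-phenyl-3,4-dihydro-2H,5H-pyrano[4,3-b]pyran-5-one (anomeric mixture) | OC1C[C@@H](c2ccccc2)C2=C(O1)C=C(C)OC2=O
F7 | step 2 | benzyl (3S)-3-[6-methyl-4-(4-methylbenzenesulfonyloxy)-2-oxo-2H-pyran-3-yl]-3-phenylpropanoate | O=C(OCc1ccccc1)C[C@@H](c1ccccc1)C1=C(OS(=O)(=O)c2ccc(C)cc2)C=C(C)OC1=O
A1 | alternative 1 | 1-(2,4,6-trihydroxyphenyl)-3-phenylpropan-1-one (2',4',6'-trihydroxydihydrochalcone) | O=C(CCc1ccccc1)c1c(O)cc(O)cc1O
A2 | alternative 1 | rac-5,7-dihydroxy-4-phenyl-6-(3-phenylpropanoyl)-3,4-dihydro-2H-chromen-2-one | O=C1CC(c2ccccc2)c2c(O)c(C(=O)CCc3ccccc3)c(O)cc2O1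
A3 | alternative 2 | 5,7-dihydroxy-4-phenyl-2H-chromen-2-one | O=c1cc(-c2ccccc2)c2c(O)cc(O)cc2o1
A4 | alternative 2 | 5,7-dihydroxy-4-phenyl-8-(3-phenylpropanoyl)-2H-chromen-2-one | O=c1cc(-c2ccccc2)c2c(O)cc(O)c(C(=O)CCc3ccccc3)c2o1
A5 | alternative 3 | 1-{2-hydroxy-4,6-bis(methoxymethoxy)-3-[(4-methylbenzenesulfonyl)(phenyl)methyl]phenyl}-3-phenylpropan-1-one (racemic) | O=C(CCc1ccccc1)c1c(O)c(C(c2ccccc2)S(=O)(=O)c2ccc(C)cc2)c(OCOC)cc1OCOC
A6 | alternative 3 | methyl (4S)-5,7-bis(methoxymethoxy)-2-oxo-4-phenyl-8-(3-phenylpropanoyl)-3,4-dihydro-2H-chromene-3-carboxylate (C3 epimers) | COC(=O)C1C(=O)Oc2c(C(=O)CCc3ccccc3)c(OCOC)cc(OCOC)c2[C@@H]1c1ccccc1
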